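## Analysis of the target

The target is a cyclohexene carrying four substituents. The ring is numbered C1 (CH bearing the isopropenyl group), C2=C3 (C3 bears a methyl), C4 (CH bearing the CH2O‑coumarinyl group), C5 (quaternary: methyl and CH2CH2CO2H) and C6 (CH2). C7 is the central carbon of the isopropenyl group and C8 is the chain methylene bonded to C5.

There are three stereocentres: C1 (S), C4 (R) and C5 (R). On the ring, the isopropenyl group, the aryloxymethyl group and the propanoic acid chain all lie on one face, and the C5 methyl lies on the other.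

The 7‑alkoxycoumarin is an electrophilic, reducible lactone that would not survive strong base, radicals, dissolving metal or osmylation, so it has to arrive late. The C1–H is doubly allylic, and the two alkenes are acid‑sensitive.

The difficulty is the quaternary C5, which sits next to the C4 stereocentre and is cis‑1,3 to the C1 substituent. Intermolecular conjugate addition to a 5‑substituted cyclohexenone would deliver the new carbon trans to that substituent, so it cannot give this relationship.

The strategy rests on that same cis‑1,3 relationship. Because the C1 and C5 carbon substituents are on one face, C7 and C8 can be joined across C6. This closes the five‑membered ring C1–C7–C8–C5–C6 of a bicyclo[3.2.1]octane. In this way the terminal methylene of a precursor isopropenyl group becomes C8, delivered to C5 from the only face it can reach.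

## Retrosynthetic reasoning

**Aryl ether and acid.** The C–O bond between the C4 methylene and the coumarin oxygen is cut first, giving alcohol 20 and umbelliferone 21. The acid is kept as its methyl ester (22) so that it cannot compete as a nucleophile in the etherification. The coumarin therefore meets only a Mitsunobu reaction and a final saponification.

**Chain on C5.** The saturated ester 19 comes from enoate 18 by conjugate reduction. The enoate double bond is cut back to an aldehyde on C5 (in 14) and the stabilised ylide 15. The aldehyde carbon is C8, so only two carbons have to be added, and the aldehyde has no α‑hydrogen.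

**C3 methyl and isopropenyl methylene.** The C3–CH3 bond is cut to the enol triflate 17, and the C7=CH2 bond is cut to the methyl ketone 16. The triflate is deliberately kept until after the oxidative step described next. Keeping C3 as an electron‑poor enol triflate means that only one electron‑rich alkene is present when the bridge is cleaved. The alternative of two trisubstituted alkenes competing for the oxidant is avoided.

**Reconnection of C7 and C8.** The acetyl carbon on C1 and the formyl carbon on C5 of 14 are joined retrosynthetically into the trisubstituted bridge alkene of 12. Forward, a Lemieux–Johnson cleavage releases both carbonyl groups, already cis across the ring, from one rigid bicycle.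

**Enol triflate and bridge alkene.** Triflate 12 goes back to ketone 10 by kinetic enolisation toward C2, the only side that gives the C2=C3 alkene. The bridge alkene of 10 goes back to tertiary alcohol 9 by syn dehydration toward C8; elimination toward the bridgehead C1 is impossible.

**Key disconnection, C5–C8.** Cutting the bond between the quaternary carbon and C8 in 9 reveals enone 8, in which C8 is a bromomethyl carbon on the C1 arm and C5 is the β‑carbon of the enone. This is the cut that creates the quaternary centre intramolecularly, from a centre (C1) that is already in hand. The forward radical cyclisation must also set C4 when the resulting α‑keto radical takes up hydrogen.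

**Radical precursor.** Bromohydrin 8 comes from the isopropenyl group of 7 by Markovnikov cohalogenation. Silyl ether 7 comes from alcohol 6. The hydroxymethyl group of 6 is cut at the C4–CH2 bond to the α‑iodoenone 4 and stannane 5, because a β‑methyl enone cannot be hydroxymethylated directly.

**Chiral pool.** Iodoenone 4 comes from enone 3. Enone 3 is the ring‑opened isomer of car‑3‑en‑5‑one 2, itself the allylic oxidation product of (+)‑3‑carene 1. The cyclopropane carbon of 1 that stays in the ring is C1 of the target, with the correct absolute configuration. The gem‑dimethyl carbon becomes C7.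

## Alternatives that were turned down

**Alternative 1:** The target ring is built by annulation onto a purchased ring, which is later cut open. The chiral imine of 2‑methylcyclohexanone A1 adds through its more substituted enamine to ethyl vinyl ketone A2, forming C5–C6. Hydrolysis and aldol condensation then form C3=C4 and give the bicyclic enone A3.
- For: the quaternary centre is made by a very dependable, scalable asymmetric Michael reaction from cheap achiral materials, with no tin or osmium. On that single point it is at least as strong as the chosen route.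
- Against: A3 still lacks both C1 and C4 as stereocentres. The four‑carbon tether of the original ring must be cut between its first and second carbon counted from C4. The enone oxygen at C2 has to be removed while the alkene is moved to C2=C3. The isopropenyl group must be introduced at C1 with no element that enforces its cis relation to the chain.
- Comparison: the chosen route is shorter after the quaternary centre and ties C5 and C4 directly to C1, whereas this one would control C1 and C4 only by conformational preference.

**Alternative 2:** A Birch‑derived, mirror‑symmetric diene is desymmetrised. The diazoacetate A4 undergoes intramolecular cyclopropanation of one enantiotopic alkene under a chiral dirhodium catalyst. This gives the cyclopropane‑fused lactone A5, with a bond from C5 to the future first chain carbon and a temporary bond from that carbon to C6.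
- For: A5 is reached in very few steps, the cis relation of the C4 and C5 substituents is locked by the lactone, and the absolute configuration comes from a catalyst, not from a stoichiometric source. In step count to the first stereodefined intermediate it beats the chosen route.
- Against: the cyclopropane must be opened selectively at the bond to C6. The chain obtained is one carbon short. C1 is an unfunctionalised allylic methylene at which the isopropenyl group would have to be installed late, cis‑1,3 to the chain, with nothing to direct it.
- Comparison: the chosen route starts from the C1 stereocentre and lets it dictate C5, which is the relationship this alternative leaves to chance.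

**Alternative 3:** The cyclohexene is made by a Diels–Alder reaction of a dearomatised phenol. The o‑quinol A6, released from its dimer by retro‑Diels–Alder reaction, adds methyl 4‑formylpent‑4‑enoate A7. This forms C4–C5 and C1–C6 and gives the bicyclo[2.2.2]octenone A8.
- For: one step sets the relative configuration at C1, C4 and C5 and installs the C2=C3 alkene with its methyl. Cleavage of the ketol bridge then gives the C1 acetyl and C4 carboxyl groups cis. On step economy and convergence it is stronger than the chosen route.
- Against: A8 is racemic unless the dearomatisation is made enantioselective or a resolution is added. The formyl group on C5 has to be reduced all the way to a methyl group in the presence of a ketone and an ester. After bridge cleavage both C1 and C4 are α to carbonyl groups and allylic, so two centres are open to epimerisation or conjugation.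
- Comparison: the chosen route takes its absolute configuration from the chiral pool, has the quaternary methyl at the right oxidation level from the start, and exposes only C1, briefly, to that risk.

Key step: step 7

## Route

Remark: the two epimers at the carbinol carbon formed in step 6 are carried together through steps 7 and 8, because that carbon becomes sp2 in step 8.

Step 1
Reactants: 1 (+)-3-carene, (1S,6R)-3,7,7-trimethylbicyclo[4.1.0]hept-3-ene
Product: 2 car-3-en-5-one, (1R,6S)-4,7,7-trimethylbicyclo[4.1.0]hept-3-en-2-one
Conditions: t-BuOOH, CrO3 (cat.), CH2Cl2, rt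
Reagents that add atoms: tert-butyl hydroperoxide, CC(C)(C)OO
Why: Chromium-catalysed allylic C–H oxidation; hydrogen is removed from the ring CH2 flanked by the alkene CH and the cyclopropane, because that allyl radical has a tertiary terminus, and oxygenation at its secondary terminus gives the β-methyl enone conjugated with the cyclopropane; neither stereocentre is touched.

Step 2
Reactants: 2 car-3-en-5-one
Product: 3 (5S)-3-methyl-5-(prop-1-en-2-yl)cyclohex-2-en-1-one
Conditions: TsOH·H2O (cat.), benzene, 60 °C, stopped at full conversion; aq. NaOH wash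
Reagents that add atoms: none
Why: Acid-catalysed homoconjugate opening of a cyclopropyl ketone: the protonated enone ionises the cyclopropane bond between the α-carbon and the gem-dimethyl carbon (tertiary cation), and E1 loss of a methyl proton gives the isopropenyl group; the ring carbon that becomes C1 is not involved and keeps its configuration, and any phenol from over-isomerisation is removed by the base wash.

Step 3
Reactants: 3 (5S)-3-methyl-5-(prop-1-en-2-yl)cyclohex-2-en-1-one
Product: 4 (5S)-2-iodo-3-methyl-5-(prop-1-en-2-yl)cyclohex-2-en-1-one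
Conditions: I2, pyridine, DMAP (cat.), CH2Cl2, 0 °C → rt
Reagents that add atoms: iodine, II
Why: α-Iodination of an enone by amine conjugate addition, iodination of the enolate and elimination of the amine (Baylis–Hillman-type addition–elimination); the isolated isopropenyl alkene is spared because iodine addition to it is reversible.

Step 4
Reactants: 4 (5S)-2-iodo-3-methyl-5-(prop-1-en-2-yl)cyclohex-2-en-1-one; 5 (tributylstannyl)methanol
Product: 6 (5S)-2-(hydroxymethyl)-3-methyl-5-(prop-1-en-2-yl)cyclohex-2-en-1-one
Conditions: Pd(PPh3)4 (cat.), dioxane, 90 °C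
Reagents that add atoms: none
Why: Stille (Kosugi–Migita) hydroxymethylation: zerovalent palladium inserts into the vinyl C–I bond, the α-oxygenated methylene group transfers from tin in preference to butyl, and reductive elimination forms the C4–CH2OH bond.

Step 5
Reactants: 6 (5S)-2-(hydroxymethyl)-3-methyl-5-(prop-1-en-2-yl)cyclohex-2-en-1-one
Product: 7 (5S)-2-{[(tert-butyldimethylsilyl)oxy]methyl}-3-methyl-5-(prop-1-en-2-yl)cyclohex-2-en-1-one
Conditions: TBSCl, imidazole, DMF, rt
Reagents that add atoms: tert-butyldimethylsilyl chloride, CC(C)(C)[Si](C)(C)Cl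
Why: Standard silylation of a primary alcohol; the ether is inert to the radical, amide-base, osmylation, titanium and magnesium steps that follow.

Step 6
Reactants: 7 (5S)-2-{[(tert-butyldimethylsilyl)oxy]methyl}-3-methyl-5-(prop-1-en-2-yl)cyclohex-2-en-1-one
Product: 8 (5S)-5-(1-bromo-2-hydroxypropan-2-yl)-2-{[(tert-butyldimethylsilyl)oxy]methyl}-3-methylcyclohex-2-en-1-one, both epimers at the carbinol carbon
Conditions: NBS, acetone/H2O, 0 °C
Reagents that add atoms: N-bromosuccinimide, O=C1CCC(=O)N1Br; water, O
Why: Bromohydrin formation: the electron-rich 1,1-disubstituted alkene forms the bromonium ion while the electron-poor tetrasubstituted enone alkene does not, and water opens it at the tertiary carbon (Markovnikov); the new carbinol centre is not controlled and does not need to be.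

Step 7
Reactants: 8 (5S)-5-(1-bromo-2-hydroxypropan-2-yl)-2-{[(tert-butyldimethylsilyl)oxy]methyl}-3-methylcyclohex-2-en-1-one
Product: 9 (1S,2S,5S)-2-{[(tert-butyldimethylsilyl)oxy]methyl}-6-hydroxy-1,6-dimethylbicyclo[3.2.1]octan-3-one, both epimers at C6, CH2OSi equatorial
Conditions: Bu3SnH (slow addition), AIBN (cat.), benzene, high dilution, 80 °C
Reagents that add atoms: none
Why: The stannyl radical abstracts bromine to give the primary radical at C8, which, once the C1 arm is axial, adds to C5, the β-carbon of the enone, and the resulting α-keto radical at C4 takes hydrogen from the stannane to carry the chain. The closest known reaction type is the 5-exo cyclisation of bromohydrins and bromo ethers of 5-isopropenylcyclohex-2-enones to bicyclo[3.2.1]octan-3-ones, including acceptors substituted at both alkene carbons. The five-membered ring C1–C7–C8–C5–C6 closes in the 5-exo-trig mode; 6-endo attack at C4 is disfavoured both by the polarity of a nucleophilic alkyl radical toward the enone and by the strain of the alternative bicycle. The configuration at C5 is fixed by the tether, because the two-atom arm can reach C5 only from the face on which it stands, so C8 ends cis to C1 and the methyl trans. The configuration at C4 is set by hydrogen transfer to the planar enoxyl radical from the exo face (the side of the one-carbon bridge C6), the endo face being screened by the new two-carbon bridge, which leaves CH2OSi equatorial and cis to C8; this is also the more stable epimer. The selectivity the step needs is cyclisation ahead of direct reduction of the primary radical, secured by a low stationary stannane concentration and by the polarity match. The free tertiary hydroxyl and the silyl ether are inert, and both carbinol epimers cyclise.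

Step 8
Reactants: 9 (1S,2S,5S)-2-{[(tert-butyldimethylsilyl)oxy]methyl}-6-hydroxy-1,6-dimethylbicyclo[3.2.1]octan-3-one
Product: 10 (1S,2S,5S)-2-{[(tert-butyldimethylsilyl)oxy]methyl}-1,6-dimethylbicyclo[3.2.1]oct-6-en-3-one
Conditions: Burgess reagent (methyl N-(triethylammoniosulfonyl)carbamate), benzene, 60 °C
Reagents that add atoms: none
Why: Burgess syn-elimination of a tertiary alcohol: in the rigid five-membered ring each carbinol epimer has a C8 hydrogen eclipsed with the C–O bond, elimination toward the bridgehead C1 is excluded by Bredt's rule, and the more substituted endocyclic alkene is expected to prevail over the exocyclic one.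

Step 9
Reactants: 10 (1S,2S,5S)-2-{[(tert-butyldimethylsilyl)oxy]methyl}-1,6-dimethylbicyclo[3.2.1]oct-6-en-3-one
Product: 12 (1S,4S,5S)-4-{[(tert-butyldimethylsilyl)oxy]methyl}-5,7-dimethylbicyclo[3.2.1]octa-2,6-dien-3-yl trifluoromethanesulfonate, via lithium enolate 11 (not isolated)
Conditions: LiN(iPr)2 (LDA), THF, −78 °C; PhNTf2, −78 → 0 °C
Reagents that add atoms: lithium diisopropylamide, [Li]N(C(C)C)C(C)C (lithium in 11 only); N-phenylbis(trifluoromethanesulfonimide), O=S(=O)(N(c1ccccc1)S(=O)(=O)C(F)(F)F)C(F)(F)F
Why: Kinetic enolate formation and O-triflation: the amide base removes the axial proton of the C2 methylene and not the tertiary C4–H next to the quaternary carbon, and trapping at low temperature prevents equilibration, which would also invite β-elimination of the silyloxy group; C4 becomes allylic and configurationally fixed.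

Step 10
Reactants: 12 (1S,4S,5S)-4-{[(tert-butyldimethylsilyl)oxy]methyl}-5,7-dimethylbicyclo[3.2.1]octa-2,6-dien-3-yl trifluoromethanesulfonate
Product: 14 (3S,5R,6S)-3-acetyl-6-{[(tert-butyldimethylsilyl)oxy]methyl}-5-formyl-5-methylcyclohex-1-en-1-yl trifluoromethanesulfonate, via exo-diol 13 (not isolated)
Conditions: OsO4 (cat.), NaIO4, 2,6-lutidine, dioxane/H2O, rt
Reagents that add atoms: osmium tetroxide, O=[Os](=O)(=O)=O (catalytic, delivers the two oxygens); sodium periodate, [Na+].[O-]I(=O)(=O)=O
Why: Lemieux–Johnson cleavage: the electrophilic oxidant adds to the exo face of the strained, electron-rich C7=C8 alkene and leaves the electron-poor enol triflate alone, and periodate cleaves the diol to the C1 acetyl and C5 formyl groups; the lutidine buffer keeps the medium near neutral so that C1, now α to a ketone, is not epimerised.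

Step 11
Reactants: 14 (3S,5R,6S)-3-acetyl-6-{[(tert-butyldimethylsilyl)oxy]methyl}-5-formyl-5-methylcyclohex-1-en-1-yl trifluoromethanesulfonate; 15 methyl (triphenylphosphoranylidene)acetate
Product: 16 methyl (2E)-3-[(1S,2S,5S)-5-acetyl-2-{[(tert-butyldimethylsilyl)oxy]methyl}-1-methyl-3-{[(trifluoromethyl)sulfonyl]oxy}cyclohex-3-en-1-yl]prop-2-enoate
Conditions: toluene, 80 °C
Reagents that add atoms: none
Why: Wittig reaction of a stabilised ylide: it reacts with the aldehyde and not with the methyl ketone, gives the E-enoate, and being neutral it neither enolises C1 nor triggers an aldol reaction between the cis acetyl and formyl groups.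

Step 12
Reactants: 16 methyl (2E)-3-[(1S,2S,5S)-5-acetyl-2-{[(tert-butyldimethylsilyl)oxy]methyl}-1-methyl-3-{[(trifluoromethyl)sulfonyl]oxy}cyclohex-3-en-1-yl]prop-2-enoate
Product: 17 methyl (2E)-3-[(1S,2S,5S)-2-{[(tert-butyldimethylsilyl)oxy]methyl}-1-methyl-5-(prop-1-en-2-yl)-3-{[(trifluoromethyl)sulfonyl]oxy}cyclohex-3-en-1-yl]prop-2-enoate
Conditions: Zn, CH2Br2, TiCl4, THF/CH2Cl2, 0 °C → rt
Reagents that add atoms: dibromomethane, BrCBr
Why: Takai–Lombardo methylenation: the non-basic zinc/titanium methylene reagent converts the ketone into the isopropenyl group without enolising the adjacent C1 stereocentre and does not touch the ester or the enol triflate.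

Step 13
Reactants: 17 methyl (2E)-3-[(1S,2S,5S)-2-{[(tert-butyldimethylsilyl)oxy]methyl}-1-methyl-5-(prop-1-en-2-yl)-3-{[(trifluoromethyl)sulfonyl]oxy}cyclohex-3-en-1-yl]prop-2-enoate
Product: 18 methyl (2E)-3-[(1S,2S,5S)-2-{[(tert-butyldimethylsilyl)oxy]methyl}-1,3-dimethyl-5-(prop-1-en-2-yl)cyclohex-3-en-1-yl]prop-2-enoate
Conditions: MeZnCl, Pd(PPh3)4 (cat.), THF, 50 °C
Reagents that add atoms: methylzinc chloride, C[Zn]Cl
Why: Negishi coupling: zerovalent palladium inserts into the C3–O triflate bond, methyl is transferred from zinc and reductive elimination gives the C2=C3 methyl alkene; the organozinc reagent does not add to the enoate.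

Step 14
Reactants: 18 methyl (2E)-3-[(1S,2S,5S)-2-{[(tert-butyldimethylsilyl)oxy]methyl}-1,3-dimethyl-5-(prop-1-en-2-yl)cyclohex-3-en-1-yl]prop-2-enoate
Product: 19 methyl 3-[(1R,2R,5S)-2-{[(tert-butyldimethylsilyl)oxy]methyl}-1,3-dimethyl-5-(prop-1-en-2-yl)cyclohex-3-en-1-yl]propanoate
Conditions: Mg, MeOH, 0 °C → rt
Reagents that add atoms: none
Why: Single-electron conjugate reduction of an α,β-unsaturated ester by magnesium in methanol; only the conjugated alkene accepts an electron, so the ring alkene and the isopropenyl group remain, and a methyl ester makes methanolysis degenerate.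

Step 15
Reactants: 19 methyl 3-[(1R,2R,5S)-2-{[(tert-butyldimethylsilyl)oxy]methyl}-1,3-dimethyl-5-(prop-1-en-2-yl)cyclohex-3-en-1-yl]propanoate
Product: 20 methyl 3-[(1R,2R,5S)-2-(hydroxymethyl)-1,3-dimethyl-5-(prop-1-en-2-yl)cyclohex-3-en-1-yl]propanoate
Conditions: HF·pyridine, pyridine, THF, 0 °C → rt
Reagents that add atoms: none
Why: Fluoride-driven cleavage of the Si–O bond under buffered conditions that leave the ester and both alkenes untouched.

Step 16
Reactants: 20 methyl 3-[(1R,2R,5S)-2-(hydroxymethyl)-1,3-dimethyl-5-(prop-1-en-2-yl)cyclohex-3-en-1-yl]propanoate; 21 umbelliferone (7-hydroxy-2H-chromen-2-one)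
Product: 22 methyl 3-[(1R,2R,5S)-1,3-dimethyl-2-{[(2-oxo-2H-chromen-7-yl)oxy]methyl}-5-(prop-1-en-2-yl)cyclohex-3-en-1-yl]propanoate
Conditions: PPh3, DIAD, THF, 0 °C → rt
Reagents that add atoms: none
Why: Mitsunobu etherification: the acidic 7-hydroxycoumarin displaces the alkoxyphosphonium group at the primary carbon by an SN2 process, so no stereocentre is involved and the lactone is not exposed to base.

Step 17
Reactants: 22 methyl 3-[(1R,2R,5S)-1,3-dimethyl-2-{[(2-oxo-2H-chromen-7-yl)oxy]methyl}-5-(prop-1-en-2-yl)cyclohex-3-en-1-yl]propanoate
Product: 24 3-[(1R,2R,5S)-1,3-dimethyl-2-{[(2-oxo-2H-chromen-7-yl)oxy]methyl}-5-(prop-1-en-2-yl)cyclohex-3-en-1-yl]propanoic acid (target), via trilithium coumarinate 23 (not isolated)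
Conditions: LiOH, THF/H2O, rt, dark; then 1 M HCl to pH 2
Reagents that add atoms: lithium hydroxide, [Li+].[OH-]
Why: Saponification of the methyl ester; hydroxide also opens the coumarin to the Z-configured 2-hydroxycinnamate, which keeps its cis geometry and closes back to the lactone on acidification.

## Compound list

1 | (+)-3-carene, (1S,6R)-3,7,7-trimethylbicyclo[4.1.0]hept-3-ene | CC1=CC[C@@H]2[C@H](C1)C2(C)C | starting material
2 | car-3-en-5-one, (1R,6S)-4,7,7-trimethylbicyclo[4.1.0]hept-3-en-2-one | CC1=CC(=O)[C@@H]2[C@H](C1)C2(C)C | intermediate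
3 | (5S)-3-methyl-5-(prop-1-en-2-yl)cyclohex-2-en-1-one | C=C(C)[C@@H]1CC(=O)C=C(C)C1 | intermediate
4 | (5S)-2-iodo-3-methyl-5-(prop-1-en-2-yl)cyclohex-2-en-1-one | C=C(C)[C@@H]1CC(=O)C(I)=C(C)C1 | intermediate
5 | (tributylstannyl)methanol | OC[Sn](CCCC)(CCCC)CCCC | starting material
6 | (5S)-2-(hydroxymethyl)-3-methyl-5-(prop-1-en-2-yl)cyclohex-2-en-1-one | C=C(C)[C@@H]1CC(=O)C(CO)=C(C)C1 | intermediate
7 | (5S)-2-{[(tert-butyldimethylsilyl)oxy]methyl}-3-methyl-5-(prop-1-en-2-yl)cyclohex-2-en-1-one | C=C(C)[C@@H]1CC(=O)C(CO[Si](C)(C)C(C)(C)C)=C(C)C1 | intermediate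
8 | (5S)-5-(1-bromo-2-hydroxypropan-2-yl)-2-{[(tert-butyldimethylsilyl)oxy]methyl}-3-methylcyclohex-2-en-1-one, both epimers at the carbinol carbon | CC(O)(CBr)[C@@H]1CC(=O)C(CO[Si](C)(C)C(C)(C)C)=C(C)C1 | intermediate
9 | (1S,2S,5S)-2-{[(tert-butyldimethylsilyl)oxy]methyl}-6-hydroxy-1,6-dimethylbicyclo[3.2.1]octan-3-one, both epimers at C6 | CC1(O)C[C@]2(C)C[C@H]1CC(=O)[C@@H]2CO[Si](C)(C)C(C)(C)C | intermediate
10 | (1S,2S,5S)-2-{[(tert-butyldimethylsilyl)oxy]methyl}-1,6-dimethylbicyclo[3.2.1]oct-6-en-3-one | CC1=C[C@]2(C)C[C@H]1CC(=O)[C@@H]2CO[Si](C)(C)C(C)(C)C | intermediate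
11 | lithium enolate of 10 (enolate toward the C2 methylene, target numbering) | CC1=C[C@]2(C)C[C@H]1C=C(O[Li])[C@@H]2CO[Si](C)(C)C(C)(C)C | intermediate
12 | (1S,4S,5S)-4-{[(tert-butyldimethylsilyl)oxy]methyl}-5,7-dimethylbicyclo[3.2.1]octa-2,6-dien-3-yl trifluoromethanesulfonate | CC1=C[C@]2(C)C[C@H]1C=C(OS(=O)(=O)C(F)(F)F)[C@@H]2CO[Si](C)(C)C(C)(C)C | intermediate
13 | 6,7-exo-cis-diol of 12 (both hydroxyls on the face of the one-carbon bridge) | C[C@@]1(O)[C@H](O)[C@]2(C)C[C@H]1C=C(OS(=O)(=O)C(F)(F)F)[C@@H]2CO[Si](C)(C)C(C)(C)C | intermediate
14 | (3S,5R,6S)-3-acetyl-6-{[(tert-butyldimethylsilyl)oxy]methyl}-5-formyl-5-methylcyclohex-1-en-1-yl trifluoromethanesulfonate | CC(=O)[C@@H]1C=C(OS(=O)(=O)C(F)(F)F)[C@H](CO[Si](C)(C)C(C)(C)C)[C@](C)(C=O)C1 | intermediate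
15 | methyl (triphenylphosphoranylidene)acetate | COC(=O)C=P(c1ccccc1)(c1ccccc1)c1ccccc1 | starting material
16 | methyl (2E)-3-[(1S,2S,5S)-5-acetyl-2-{[(tert-butyldimethylsilyl)oxy]methyl}-1-methyl-3-{[(trifluoromethyl)sulfonyl]oxy}cyclohex-3-en-1-yl]prop-2-enoate | CC(=O)[C@@H]1C=C(OS(=O)(=O)C(F)(F)F)[C@H](CO[Si](C)(C)C(C)(C)C)[C@](C)(/C=C/C(=O)OC)C1 | intermediate
17 | methyl (2E)-3-[(1S,2S,5S)-2-{[(tert-butyldimethylsilyl)oxy]methyl}-1-methyl-5-(prop-1-en-2-yl)-3-{[(trifluoromethyl)sulfonyl]oxy}cyclohex-3-en-1-yl]prop-2-enoate | C=C(C)[C@@H]1C=C(OS(=O)(=O)C(F)(F)F)[C@H](CO[Si](C)(C)C(C)(C)C)[C@](C)(/C=C/C(=O)OC)C1 | intermediate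
18 | methyl (2E)-3-[(1S,2S,5S)-2-{[(tert-butyldimethylsilyl)oxy]methyl}-1,3-dimethyl-5-(prop-1-en-2-yl)cyclohex-3-en-1-yl]prop-2-enoate | C=C(C)[C@@H]1C=C(C)[C@H](CO[Si](C)(C)C(C)(C)C)[C@](C)(/C=C/C(=O)OC)C1 | intermediate
19 | methyl 3-[(1R,2R,5S)-2-{[(tert-butyldimethylsilyl)oxy]methyl}-1,3-dimethyl-5-(prop-1-en-2-yl)cyclohex-3-en-1-yl]propanoate | C=C(C)[C@@H]1C=C(C)[C@H](CO[Si](C)(C)C(C)(C)C)[C@](C)(CCC(=O)OC)C1 | intermediate
20 | methyl 3-[(1R,2R,5S)-2-(hydroxymethyl)-1,3-dimethyl-5-(prop-1-en-2-yl)cyclohex-3-en-1-yl]propanoate | C=C(C)[C@@H]1C=C(C)[C@H](CO)[C@](C)(CCC(=O)OC)C1 | intermediate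
21 | umbelliferone (7-hydroxy-2H-chromen-2-one) | O=c1ccc2ccc(O)cc2o1 | starting material
22 | methyl 3-[(1R,2R,5S)-1,3-dimethyl-2-{[(2-oxo-2H-chromen-7-yl)oxy]methyl}-5-(prop-1-en-2-yl)cyclohex-3-en-1-yl]propanoate | C=C(C)[C@@H]1C=C(C)[C@H](COc2ccc3ccc(=O)oc3c2)[C@](C)(CCC(=O)OC)C1 | intermediate
23 | trilithium salt of the ring-opened (Z)-2-hydroxycinnamate carboxylate derived from 22 | C=C(C)[C@@H]1C=C(C)[C@H](COc2ccc(/C=C\C(=O)[O-])c([O-])c2)[C@](C)(CCC(=O)[O-])C1.[Li+].[Li+].[Li+] | intermediate
24 | 3-[(1R,2R,5S)-1,3-dimethyl-2-{[(2-oxo-2H-chromen-7-yl)oxy]methyl}-5-(prop-1-en-2-yl)cyclohex-3-en-1-yl]propanoic acid | C=C(C)[C@@H]1C=C(C)[C@H](COc2ccc3ccc(=O)oc3c2)[C@](C)(CCC(=O)O)C1 | target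

## Step count and least certain steps

Total: 17 steps. Longest linear sequence: 17 steps, from 1 to 24; compounds 5, 15 and 21 are purchased.

**Step 7 (key step).** The most likely failure is hydrogen transfer to the primary radical before it cyclises. The arm must first become axial, and the acceptor carbon is fully substituted. A second possible failure is poor facial selectivity in the hydrogen transfer to C4.
Fallback: give up the stannane chain and close the ring by a metal-mediated reductive conjugate addition, with Zn and NiCl2·6H2O in pyridine/THF. No hydrogen-atom donor is present, and the sequence ends with protonation of a metal enolate under equilibrating conditions, which favours the equatorial CH2OSi group. The fallback sets out from 8 and comes back at 9; it makes no new compound.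

**Step 2.** The cation formed on ring opening may lose the ring proton at C1 instead of a methyl proton. Alternatively, the isopropenyl alkene may be re-protonated and drift into the ring, ending in aromatisation and loss of the stereocentre.
Fallback: separate capture from elimination. From 2, aqueous acid (dilute HClO4 in acetone/H2O) opens the cyclopropane with water to give the tertiary alcohol (5S)-5-(2-hydroxypropan-2-yl)-3-methylcyclohex-2-en-1-one F1. F1 is then dehydrated by an E2 process through its chlorosulfite (SOCl2, pyridine, 0 °C), which removes the accessible methyl hydrogens and returns to the route at 3.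

**Step 8.** The syn-elimination may run toward the methyl group and give the exocyclic alkene, which is useless for the cleavage.
Fallback: accept that regiochemistry and correct it under thermodynamic control. From 9, dehydration with SOCl2/pyridine gives (1S,2S,5S)-2-{[(tert-butyldimethylsilyl)oxy]methyl}-1-methyl-6-methylidenebicyclo[3.2.1]octan-3-one F2 (also the expected by-product of step 8). F2 is isomerised with catalytic I2 in refluxing benzene to the more stable endocyclic alkene, coming back at 10.

**Step 12.** The Lewis acidic titanium reagent may react sluggishly with the hindered ketone. Prolonged exposure could then enolise C1, which is α to the ketone and allylic, with loss of the cis relationship.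
Fallback: build the methylene group by addition and elimination. From 16, Me3SiCH2MgCl/CeCl3 in THF at −78 °C adds to the ketone without enolisation and gives the β-hydroxysilane methyl (2E)-3-[(1S,2S,5S)-2-{[(tert-butyldimethylsilyl)oxy]methyl}-5-[2-hydroxy-1-(trimethylsilyl)propan-2-yl]-1-methyl-3-{[(trifluoromethyl)sulfonyl]oxy}cyclohex-3-en-1-yl]prop-2-enoate F3. Acid-induced Peterson elimination (AcOH, NaOAc, 50 °C) can place the alkene only between C7 and the former silylmethyl carbon, coming back at 17.

**Step 17.** The opened coumarinate may isomerise to the trans acid, which cannot relactonise, or hydroxide may add to the coumarin.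
Fallback: remove hydroxide from the last stage. From 20, saponification (LiOH, THF/H2O) gives 3-[(1R,2R,5S)-2-(hydroxymethyl)-1,3-dimethyl-5-(prop-1-en-2-yl)cyclohex-3-en-1-yl]propanoic acid F4. The carboxylate is alkylated with allyl bromide and KHCO3 in DMF to prop-2-en-1-yl 3-[(1R,2R,5S)-2-(hydroxymethyl)-1,3-dimethyl-5-(prop-1-en-2-yl)cyclohex-3-en-1-yl]propanoate F5. Mitsunobu reaction with 21 gives prop-2-en-1-yl 3-[(1R,2R,5S)-1,3-dimethyl-2-{[(2-oxo-2H-chromen-7-yl)oxy]methyl}-5-(prop-1-en-2-yl)cyclohex-3-en-1-yl]propanoate F6. The allyl group is then removed with Pd(PPh3)4 and morpholine in THF at rt, coming back at 24.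

## Further compounds

F0 | step 7 | none | none
F1 | step 2 | (5S)-5-(2-hydroxypropan-2-yl)-3-methylcyclohex-2-en-1-one | CC(C)(O)[C@@H]1CC(=O)C=C(C)C1
F2 | step 8 | (1S,2S,5S)-2-{[(tert-butyldimethylsilyl)oxy]methyl}-1-methyl-6-methylidenebicyclo[3.2.1]octan-3-one | C=C1C[C@]2(C)C[C@H]1CC(=O)[C@@H]2CO[Si](C)(C)C(C)(C)C
F3 | step 12 | methyl (2E)-3-[(1S,2S,5S)-2-{[(tert-butyldimethylsilyl)oxy]methyl}-5-[2-hydroxy-1-(trimethylsilyl)propan-2-yl]-1-methyl-3-{[(trifluoromethyl)sulfonyl]oxy}cyclohex-3-en-1-yl]prop-2-enoate, both carbinol epimers | CC(O)(C[Si](C)(C)C)[C@@H]1C=C(OS(=O)(=O)C(F)(F)F)[C@H](CO[Si](C)(C)C(C)(C)C)[C@](C)(/C=C/C(=O)OC)C1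
F4 | step 17 | 3-[(1R,2R,5S)-2-(hydroxymethyl)-1,3-dimethyl-5-(prop-1-en-2-yl)cyclohex-3-en-1-yl]propanoic acid | C=C(C)[C@@H]1C=C(C)[C@H](CO)[C@](C)(CCC(=O)O)C1
F5 | step 17 | prop-2-en-1-yl 3-[(1R,2R,5S)-2-(hydroxymethyl)-1,3-dimethyl-5-(prop-1-en-2-yl)cyclohex-3-en-1-yl]propanoate | C=C(C)[C@@H]1C=C(C)[C@H](CO)[C@](C)(CCC(=O)OCC=C)C1
F6 | step 17 | prop-2-en-1-yl 3-[(1R,2R,5S)-1,3-dimethyl-2-{[(2-oxo-2H-chromen-7-yl)oxy]methyl}-5-(prop-1-en-2-yl)cyclohex-3-en-1-yl]propanoate | C=C(C)[C@@H]1C=C(C)[C@H](COc2ccc3ccc(=O)oc3c2)[C@](C)(CCC(=O)OCC=C)C1
A1 | alternative 1 | 2-methylcyclohexanone | CC1CCCCC1=O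
A2 | alternative 1 | ethyl vinyl ketone (pent-1-en-3-one) | CCC(=O)C=C
A3 | alternative 1 | (R)-1,4a-dimethyl-4,4a,5,6,7,8-hexahydronaphthalen-2(3H)-one | CC1=C2CCCC[C@]2(C)CCC1=O
A4 | alternative 2 | (2,6-dimethylcyclohexa-2,5-dien-1-yl)methyl diazoacetate | CC1=CCC=C(C)C1COC(=O)C=[N+]=[N-]
A5 | alternative 2 | tricyclic cyclopropane-fused lactone | CC1=CC[C@H]2[C@H]3C(=O)OC[C@@H]1[C@@]23C
A6 | alternative 3 | 6-hydroxy-3,6-dimethylcyclohexa-2,4-dien-1-one | CC1=CC(=O)C(C)(O)C=C1
A7 | alternative 3 | methyl 4-formylpent-4-enoate | C=C(C=O)CCC(=O)OC
A8 | alternative 3 | bicyclo[2.2.2]octenone adduct (formyl endo, ester chain syn to the ketol bridge) | O=C[C@@]1(CCC(=O)OC)C[C@H]2C=C(C)[C@@H]1C(=O)[C@@]2(C)O
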